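**Retrosynthetic overview**
1. 18 ⇒ ester C–O bond: the lithium alkoxide of the (S,E)-hydroxy lactone 14 attacks the (Z)-epoxy lactone 15 at the acyl carbon. This opening releases the (S)-α-hydroxy ketone, so the acid half needs no protecting group and no coupling reagent.
2. 14 ⇒ acyclic (S,E)-γ-keto acid 10: the carboxyl O adds to the C-4 ketone and water is lost toward CH3. This closes the only ring of 18 (step 4).
3. 10 and 15 ⇒ one enantioselective epoxidation applied to the geometric isomers 6 (E) and 7 (Z). It sets both (S) centres.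
4. 7 ⇒ 6 by E→Z photoisomerisation; 6 ⇒ α-angelica lactone 1 + tetradecanal 2.
5. Ring order: the purchased furanone ring is only a carrier and is opened in both halves. The ring present in 18 is formed once, in step 4, before the ester bond.

Target as read from the SMILES: an (E)-tetradecylidene γ-methylene lactone with an (S) carbinol carbon. It is O-acylated by (2Z)-2-[(1S)-1-hydroxy-2-oxopropyl]hexadec-2-enoic acid.

Assumption: the plant is taken to build the lactone from the acyclic C16 + C3 γ-keto acid (secobutanolide acid) by carboxyl-to-ketone lactol closure and loss of water. The ester is taken to arise by acyl transfer from a second C19 unit of the same (S) series.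

**Step 1**
Reactants: 1 α-angelica lactone (5-methylfuran-2(3H)-one); 2 tetradecanal
Product: 6 (3E)-5-methyl-3-tetradecylidenefuran-2(3H)-one, via lithium 5-methylfuran-2-olate 3 (not isolated), via lithium 1-(5-methyl-2-oxo-2,3-dihydrofuran-3-yl)tetradecan-1-olate 4 (not isolated), via 1-(5-methyl-2-oxo-2,3-dihydrofuran-3-yl)tetradecyl acetate 5 (not isolated)
Conditions: LiHMDS, THF, −78 °C; 2; Ac2O, −78 → 0 °C; Et3N, 0 °C → rt
Reagents that add atoms: none
Why: Aldol condensation run as aldol addition/O-acetylation/E1cB: dienolate 3 adds kinetically through its α-carbon (closed transition state, γ-carbon blocked by the methyl group), the aldolate is trapped as acetate 5 before retro-aldol, and the very acidic H-3 (aromatic furanolate) lets Et3N expel acetate to give mainly the less strained E-alkylidene; no stereocentre remains, and any minor Z-isomer is added to 7.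

**Step 2**
Reactants: 6 (3E)-5-methyl-3-tetradecylidenefuran-2(3H)-one
Product: 7 (3Z)-5-methyl-3-tetradecylidenefuran-2(3H)-one
Conditions: hν (365 nm), thioxanthone (5 mol %), degassed toluene, rt; SiO2 separation, recovered 6 recycled
Reagents that add atoms: none
Why: Triplet-sensitised E/Z photoisomerisation: only the exocyclic C=C can twist in the excited dienyl lactone, so a photostationary E/Z mixture forms from which 7 is separated while 6 is recycled or fed to step 3; air is excluded to avoid singlet-oxygen ene chemistry.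

**Step 3**
Reactants: 6 (3E)-5-methyl-3-tetradecylidenefuran-2(3H)-one
Product: 10 (2E)-2-[(1S)-1-hydroxy-2-oxopropyl]hexadec-2-enoic acid, via (1R,4E,5S)-1-methyl-4-tetradecylidene-2,6-dioxabicyclo[3.1.0]hexan-3-one 8 (not isolated), via (3E,4S)-4,5-dihydroxy-5-methyl-3-tetradecylideneoxolan-2-one 9 (not isolated)
Conditions: (S,S)-Jacobsen Mn(salen)Cl (5 mol %), 4-phenylpyridine N-oxide (20 mol %), aq NaOCl (pH 11.3), CH2Cl2, 0 °C; phase cut; PPTS (cat.), THF–H2O, 0 °C → rt
Reagents that add atoms: sodium hypochlorite [Na+].[O-]Cl; water O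
Why: Jacobsen–Katsuki epoxidation followed by acid-catalysed oxirane hydrolysis: the ring-cis, conjugated, O-substituted C4=C5 bond is the olefin class this catalyst handles best and is far more electron-rich than the ester-conjugated alkylidene, the (S,S)-catalyst delivers oxygen to the face that makes the carbon next to the conjugating sp2 carbon S (same sense as indene → (1S,2R)-oxide and 2,2-dimethylchromene → (3S,4S)-oxide), and water opens the acyloxy-oxirane only at its ketal carbon, so the new C–O bond at the stereocentre is kept and lactol 9 opens to keto acid 10 (handled as the ring–chain mixture).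

**Step 4**
Reactants: 10 (2E)-2-[(1S)-1-hydroxy-2-oxopropyl]hexadec-2-enoic acid
Product: 14 (3E,4S)-4-hydroxy-5-methylidene-3-tetradecylideneoxolan-2-one (isoobtusilactone A), via trimethylsilyl (2E)-2-[(1S)-2-oxo-1-(trimethylsilyloxy)propyl]hexadec-2-enoate 11 (not isolated), via (3S,4E)-2-methyl-5-oxo-4-tetradecylidene-3-(trimethylsilyloxy)oxolan-2-yl triflate 12 (not isolated), via (3E,4S)-5-methylidene-3-tetradecylidene-4-(trimethylsilyloxy)oxolan-2-one 13 (not isolated)
Conditions: TMSOTf (2.2 equiv), 2,6-lutidine (6 equiv), CH2Cl2, −78 → 0 °C; Tf2O (1.1 equiv), −78 → −30 °C; 1 M aq citric acid–THF, 0 °C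
Reagents that add atoms: none
Why: Proposed new method: cyclodehydration (enol lactonisation) of the γ-keto acid, in which, after transient O-silylation, Tf2O triflates either carbonyl of 11 and the other one closes the five-membered ring (carboxyl O to C-4, the bond of lactol 9), both paths converging on pseudo-acid triflate 12, from which the hindered base removes a proton of the exposed CH3 rather than the shielded, O-substituted C-3 methine (which is no longer α to a ketone once the ring is closed), giving the exocyclic enol lactone with C-3 (S) untouched; closest known reaction types are the cyclodehydration of levulinic acid to angelica lactone via pseudo-acyl derivatives, the Gassman TMSOTf/amine conversion of ketals into the less substituted enol ethers, and the Noyori TMSOTf/base epoxide → allyl silyl ether isomerisation.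

**Step 5**
Reactants: 7 (3Z)-5-methyl-3-tetradecylidenefuran-2(3H)-one
Product: 15 (1R,4Z,5S)-1-methyl-4-tetradecylidene-2,6-dioxabicyclo[3.1.0]hexan-3-one
Conditions: (S,S)-Jacobsen Mn(salen)Cl (5 mol %), 4-phenylpyridine N-oxide (20 mol %), aq NaOCl (pH 11.3), CH2Cl2, 0 °C; cold NaHCO3 wash, short Et3N-deactivated SiO2 plug, used the same day
Reagents that add atoms: sodium hypochlorite [Na+].[O-]Cl
Why: Jacobsen–Katsuki epoxidation with the same chemo- and face selectivity as in step 3 (the Z-chain points away from the reacting bond), setting the carbinol carbon as S; enol-ester epoxides of this kind can be isolated if kept cold and free of acid.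

**Step 6**
Reactants: 14 isoobtusilactone A; 15 (1R,4Z,5S)-epoxy lactone
Product: 18 (3S,4E)-2-methylidene-5-oxo-4-tetradecylideneoxolan-3-yl (2Z)-2-[(1S)-1-hydroxy-2-oxopropyl]hexadec-2-enoate (target), via lithium (3S,4E)-2-methylidene-5-oxo-4-tetradecylideneoxolan-3-olate 16 (not isolated), via lithium alkoxide of the target 17 (not isolated)
Conditions: 14 (1.2 equiv), LiHMDS (1.15 equiv), THF, −78 °C; 15 (1.0 equiv), −78 → −40 °C; AcOH, −78 °C
Reagents that add atoms: none
Why: Proposed new method: acyl transfer by ring opening, in which alkoxide 16 attacks the lactone C=O of neutral, strain-activated 15 (the enol lactone of 16 sits in an anionic aggregate and is the poorer electrophile), and collapse of the tetrahedral intermediate breaks the acyl–O bond so that the released α-epoxy alkoxide unzips to methyl ketone plus C-1′ alkoxide 17; the C-1′–O bond made in step 5 is never touched (S retained), the masked OH cannot self-acylate, and no nucleophilic catalyst is present that could isomerise the Z-enoate; closest known reaction types are the alkaline acyl cleavage of enol-acetate epoxides to α-ketols (steroid 17α-hydroxy-20-ketone synthesis) and the Holton–Ojima coupling of hindered lithium alkoxides with strained β-lactam acyl donors.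

**Compound list**
1 | α-angelica lactone (5-methylfuran-2(3H)-one) | CC1=CCC(=O)O1 | starting material
2 | tetradecanal | CCCCCCCCCCCCCC=O | starting material
3 | lithium 5-methylfuran-2-olate | Cc1ccc([O-])o1.[Li+] | intermediate
4 | lithium 1-(5-methyl-2-oxo-2,3-dihydrofuran-3-yl)tetradecan-1-olate (racemic diastereomer mixture) | CC1=CC(C([O-])CCCCCCCCCCCCC)C(=O)O1.[Li+] | intermediate
5 | 1-(5-methyl-2-oxo-2,3-dihydrofuran-3-yl)tetradecyl acetate (racemic diastereomer mixture) | CC1=CC(C(OC(C)=O)CCCCCCCCCCCCC)C(=O)O1 | intermediate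
6 | (3E)-5-methyl-3-tetradecylidenefuran-2(3H)-one | O=C1OC(C)=C/C1=C\CCCCCCCCCCCCC | intermediate
7 | (3Z)-5-methyl-3-tetradecylidenefuran-2(3H)-one | O=C1OC(C)=C/C1=C/CCCCCCCCCCCCC | intermediate
8 | (1R,4E,5S)-1-methyl-4-tetradecylidene-2,6-dioxabicyclo[3.1.0]hexan-3-one | O=C1O[C@@]2(C)O[C@H]2/C1=C\CCCCCCCCCCCCC | intermediate
9 | (3E,4S)-4,5-dihydroxy-5-methyl-3-tetradecylideneoxolan-2-one (lactol, C-5 epimers) | CC1(O)OC(=O)/C(=C/CCCCCCCCCCCCC)[C@@H]1O | intermediate
10 | (2E)-2-[(1S)-1-hydroxy-2-oxopropyl]hexadec-2-enoic acid | OC(=O)/C(=C/CCCCCCCCCCCCC)[C@H](O)C(C)=O | intermediate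
11 | trimethylsilyl (2E)-2-[(1S)-2-oxo-1-(trimethylsilyloxy)propyl]hexadec-2-enoate | C[Si](C)(C)OC(=O)/C(=C/CCCCCCCCCCCCC)[C@H](O[Si](C)(C)C)C(C)=O | intermediate
12 | (3S,4E)-2-methyl-5-oxo-4-tetradecylidene-3-(trimethylsilyloxy)oxolan-2-yl triflate (C-2 epimers) | CC1(OS(=O)(=O)C(F)(F)F)OC(=O)/C(=C/CCCCCCCCCCCCC)[C@@H]1O[Si](C)(C)C | intermediate
13 | (3E,4S)-5-methylidene-3-tetradecylidene-4-(trimethylsilyloxy)oxolan-2-one | C=C1OC(=O)/C(=C/CCCCCCCCCCCCC)[C@@H]1O[Si](C)(C)C | intermediate
14 | (3E,4S)-4-hydroxy-5-methylidene-3-tetradecylideneoxolan-2-one (isoobtusilactone A) | C=C1OC(=O)/C(=C/CCCCCCCCCCCCC)[C@@H]1O | intermediate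
15 | (1R,4Z,5S)-1-methyl-4-tetradecylidene-2,6-dioxabicyclo[3.1.0]hexan-3-one | O=C1O[C@@]2(C)O[C@H]2/C1=C/CCCCCCCCCCCCC | intermediate
16 | lithium (3S,4E)-2-methylidene-5-oxo-4-tetradecylideneoxolan-3-olate | C=C1OC(=O)/C(=C/CCCCCCCCCCCCC)[C@@H]1[O-].[Li+] | intermediate
17 | lithium alkoxide of the target (O-1′) | C=C1OC(=O)/C(=C/CCCCCCCCCCCCC)[C@@H]1OC(=O)/C(=C\CCCCCCCCCCCCC)[C@H]([O-])C(C)=O.[Li+] | intermediate
18 | (3S,4E)-2-methylidene-5-oxo-4-tetradecylideneoxolan-3-yl (2Z)-2-[(1S)-1-hydroxy-2-oxopropyl]hexadec-2-enoate | C=C1OC(=O)/C(=C/CCCCCCCCCCCCC)[C@@H]1OC(=O)/C(=C\CCCCCCCCCCCCC)[C@H](O)C(C)=O | target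

**Step count**
- Total: 6 steps.
- Longest linear sequence: 4 steps (1 → 2 → 5 → 6, or 1 → 3 → 4 → 6).

**Steps most likely to fail**

Step 4 (ring closure). The cation or triflate 12 may lose H-3, or H-3 may migrate. Either path destroys the stereocentre and gives furan-2,4-dione-type products. Tf2O may also attack the silyl ether.

The fallback sets out from 8 and comes back at 14. The hydrolysis in step 3 is omitted and 8 is isolated exactly as 15. TMSOTf/2,6-lutidine (CH2Cl2, −78 °C) opens the oxirane anti at the ketal carbon. This gives 12 as the isomer with OTf trans to OSiMe3, that is, cis to H-3, so only the CH3 hydrogens can become antiperiplanar. DBU then effects E2 elimination to 13, and citric acid gives 14. This is an epoxide → allylic alcohol isomerisation with the ring kept, not a cyclodehydration. It makes no compound that is not already in the list (F0).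

Step 6 (acyl transfer). Possible failures are alkoxide addition to the alkylidene/vinyl-oxirane terminus of 15, self-acylation of 16, and further acylation of 17.

The fallback sets out from 15 (with 14) and comes back at 18.
- 15 is hydrolysed as in step 3 through the (3Z,4S)-lactol F1 to (2Z)-2-[(1S)-1-hydroxy-2-oxopropyl]hexadec-2-enoic acid F2.
- TESOTf/2,6-lutidine gives the triethylsilyl ester/triethylsilyl ether F3.
- Its silyl ester is cleaved with aq AcOH–THF to the O-TES acid F4.
- F4 is esterified with 14 under Shiina conditions (MNBA, Et3N, cat. DMAP, toluene, 0 °C) to the O-TES ether of the target F5.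
- HF·pyridine gives 18.

This is a protected-acid/activating-reagent esterification instead of the epoxide opening.

Step 5 (and the same oxidation in step 3). The substrate class is untested for sense and level of induction, and 15 is labile. Two separately made (S) units are joined, so residual minor enantiomers end up mainly in the separable (S,R)/(R,S) diastereomers. If the sense is inverted, the (R,R)-catalyst is used instead.

The fallback sets out from 7 and comes back at 18. DMDO (acetone, −20 °C, evaporation only) gives 15 together with its enantiomer, the (1S,4Z,5R)-epoxy lactone F6. The racemate is coupled with enantiopure 16 as in step 6, which gives 17 and the lithium alkoxide of the (1′R)-epimer F7. After the AcOH quench these become 18 and the (1′R)-epimer of the target F8, which are separated by chromatography. This replaces catalyst control with separation of covalent diastereomers.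

**Further compounds**
F0 | step 4 | none | none
F1 | step 6 | (3Z,4S)-4,5-dihydroxy-5-methyl-3-tetradecylideneoxolan-2-one (lactol, C-5 epimers) | CC1(O)OC(=O)/C(=C\CCCCCCCCCCCCC)[C@@H]1O
F2 | step 6 | (2Z)-2-[(1S)-1-hydroxy-2-oxopropyl]hexadec-2-enoic acid | OC(=O)/C(=C\CCCCCCCCCCCCC)[C@H](O)C(C)=O
F3 | step 6 | triethylsilyl (2Z)-2-[(1S)-2-oxo-1-(triethylsilyloxy)propyl]hexadec-2-enoate | CC[Si](CC)(CC)OC(=O)/C(=C\CCCCCCCCCCCCC)[C@H](O[Si](CC)(CC)CC)C(C)=O
F4 | step 6 | (2Z)-2-[(1S)-2-oxo-1-(triethylsilyloxy)propyl]hexadec-2-enoic acid | OC(=O)/C(=C\CCCCCCCCCCCCC)[C@H](O[Si](CC)(CC)CC)C(C)=O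
F5 | step 6 | O-triethylsilyl ether of the target | C=C1OC(=O)/C(=C/CCCCCCCCCCCCC)[C@@H]1OC(=O)/C(=C\CCCCCCCCCCCCC)[C@H](O[Si](CC)(CC)CC)C(C)=O
F6 | step 5 | (1S,4Z,5R)-1-methyl-4-tetradecylidene-2,6-dioxabicyclo[3.1.0]hexan-3-one | O=C1O[C@]2(C)O[C@@H]2/C1=C/CCCCCCCCCCCCC
F7 | step 5 | lithium alkoxide of the (1′R)-epimer of the target | C=C1OC(=O)/C(=C/CCCCCCCCCCCCC)[C@@H]1OC(=O)/C(=C\CCCCCCCCCCCCC)[C@@H]([O-])C(C)=O.[Li+]
F8 | step 5 | (3S,4E)-2-methylidene-5-oxo-4-tetradecylideneoxolan-3-yl (2Z)-2-[(1R)-1-hydroxy-2-oxopropyl]hexadec-2-enoate | C=C1OC(=O)/C(=C/CCCCCCCCCCCCC)[C@@H]1OC(=O)/C(=C\CCCCCCCCCCCCC)[C@@H](O)C(C)=O
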